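The furan ring (O1, C2, C3, C3a, C7a) is disconnected at C2=C3 and O1–C2. Because C3 bears a methyl group and C2 a CH2–C arm, C3 and its methyl are taken from the acetyl group of an ortho-hydroxyacetophenone, and C2 and the arm from the three carbons of a silyl propargyl ether. One operation, a CuBr-mediated carbene–alkyne coupling of the ketone N-tosylhydrazone followed by addition of the neighbouring phenoxide to the allene so formed, makes both bonds and the ring and delivers the side chain at its final length. The precursor is the tosylhydrazone of a 4-aryl-2-hydroxy-3,6-dimethoxyacetophenone whose distal phenol is masked as a benzyl ether.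

Key step: step 7

Remark on the chemistry: hydrazone 12 is drawn as the E isomer; the geometry does not matter for step 7, since either isomer gives the same diazoalkane.

Step 1
Reactants: 1 2-hydroxy-5-methoxybenzaldehyde
Product: 2 3-bromo-2-hydroxy-5-methoxybenzaldehyde
Conditions: Br2 (1.05 equiv), NaOAc, AcOH, rt
Reagents that add atoms: bromine, BrBr
Why: Electrophilic aromatic bromination: the hydroxyl group is the strongest director and its para carbon is blocked by methoxy, so bromine should enter the free carbon ortho to it (C3), with NaOAc taking up the HBr.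

Step 2
Reactants: 2 3-bromo-2-hydroxy-5-methoxybenzaldehyde
Product: 3 3-bromo-2,5-dimethoxybenzaldehyde
Conditions: MeI, K2CO3, DMF, rt
Reagents that add atoms: iodomethane, CI
Why: Williamson O-methylation: the phenoxide formed with K2CO3 displaces iodide from MeI (SN2), and no other acidic site is present.

Step 3
Reactants: 3 3-bromo-2,5-dimethoxybenzaldehyde
Product: 5 3-bromo-2,5-dimethoxyphenol, via 3-bromo-2,5-dimethoxyphenyl formate 4 (not isolated)
Conditions: mCPBA, CH2Cl2, rt; aq NaHCO3 wash; then K2CO3 (cat.), MeOH, rt
Reagents that add atoms: mCPBA, OOC(=O)c1cccc(Cl)c1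
Why: Baeyer–Villiger oxidation of an ortho-alkoxybenzaldehyde (Dakin-type): in the Criegee adduct the electron-rich aryl group migrates in preference to hydride to give formate 4, which mild methanolysis cleaves without touching the aryl bromide or the methyl ethers.

Step 4
Reactants: 5 3-bromo-2,5-dimethoxyphenol
Product: 8 1-(4-bromo-2-hydroxy-3,6-dimethoxyphenyl)ethanone, via 3-bromo-2,5-dimethoxyphenyl acetate 6 (not isolated), via ketone difluoroboron chelate 7 (not isolated)
Conditions: Ac2O (1.2 equiv), BF3·OEt2 (3 equiv), AcOH, rt then 90 °C; then MeOH/H2O, 60 °C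
Reagents that add atoms: acetic anhydride, CC(=O)OC(C)=O
Why: BF3-promoted O-acetylation and Fries rearrangement in one flask: the acyl group should move to C6, the only free ortho carbon, because the para carbon is flanked by bromine and methoxy and the six-membered difluoroboron chelate 7 is the thermodynamic sink, while BF3 (unlike AlCl3 or BCl3) leaves aryl methyl ethers intact and the chelate is opened by warm aqueous methanol.

Step 5
Reactants: 8 1-(4-bromo-2-hydroxy-3,6-dimethoxyphenyl)ethanone; 9 4-(benzyloxy)phenylboronic acid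
Product: 10 1-[4-(4-benzyloxyphenyl)-2-hydroxy-3,6-dimethoxyphenyl]ethanone
Conditions: Pd(dppf)Cl2 (5 mol%), K2CO3, 1,4-dioxane/H2O, 90 °C
Reagents that add atoms: none
Why: Suzuki–Miyaura coupling: the C–Br bond para to the acetyl group adds readily to zerovalent palladium generated from Pd(dppf)Cl2, the free phenol is tolerated as its phenoxide in aqueous carbonate, and placing this coupling after the BF3 step keeps the benzyl ether away from the Lewis acid.

Step 6
Reactants: 10 1-[4-(4-benzyloxyphenyl)-2-hydroxy-3,6-dimethoxyphenyl]ethanone; 11 4-methylbenzenesulfonohydrazide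
Product: 12 N'-{(E)-1-[4-(4-benzyloxyphenyl)-2-hydroxy-3,6-dimethoxyphenyl]ethylidene}-4-methylbenzenesulfonohydrazide
Conditions: EtOH, AcOH (cat.), 80 °C
Reagents that add atoms: none
Why: Acid-catalysed condensation of the ketone with the sulfonohydrazide to the N-tosylhydrazone, driven by crystallisation of the product from hot ethanol; the carbonyl flanked by OH and OMe is hindered, so acid and prolonged heating are planned.

Step 7
Reactants: 12 N'-{(E)-1-[4-(4-benzyloxyphenyl)-2-hydroxy-3,6-dimethoxyphenyl]ethylidene}-4-methylbenzenesulfonohydrazide; 13 tert-butyldimethyl(prop-2-yn-1-yloxy)silane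
Product: 16 tert-butyl{2-[6-(4-benzyloxyphenyl)-4,7-dimethoxy-3-methyl-1-benzofuran-2-yl]ethoxy}dimethylsilane, via diazoalkane 14 (not isolated), via aryl allene 15 (not isolated)
Conditions: CuBr (10 mol%), Cs2CO3 (3 equiv), 13 (3 equiv), MeCN, 100 °C, sealed tube, N2
Reagents that add atoms: none
Why: Cs2CO3 converts 12 into diazoalkane 14 (Bamford–Stevens), which the copper acetylide formed from 13 and CuBr decomposes to a copper carbene; migration of the alkynyl group from copper to the carbene carbon makes the C3–C2 bond, and protonation of the resulting propargyl/allenyl copper species at the remote carbon gives allene 15. The ortho phenoxide then adds to the central allene carbon across the distal C=C bond (5-exo-dig), forming O1–C2 and the furan ring, and protonation of the furylmethyl anion at the former internal alkyne carbon gives the aromatic benzofuran with its CH2CH2OTBS arm. The closest known reaction type is the CuBr-catalysed coupling of ortho-hydroxyaryl N-tosylhydrazones with terminal alkynes to 2-alkylbenzofurans, together with the related copper-catalysed synthesis of trisubstituted allenes from ketone tosylhydrazones. No stereocentre is formed, and the axial chirality of 15 is lost on aromatisation. The carbene–alkyne coupling must outrun 1,2-hydride shift to the vinylarene and azine formation, which the excess alkyne and fast alkynyl migration on copper should secure; oxygen must attack the central rather than the terminal allene carbon, which is secured because only central attack gives a delocalised carbanion and a five-membered ring, whereas six-membered closure would generate an unstabilised vinyl anion. The alkyl silyl ether, the benzyl ether and the methyl ethers are inert to carbonate in MeCN, and the unactivated alkyne is not attacked directly by the phenoxide.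

Step 8
Reactants: 16 tert-butyl{2-[6-(4-benzyloxyphenyl)-4,7-dimethoxy-3-methyl-1-benzofuran-2-yl]ethoxy}dimethylsilane
Product: 17 2-[6-(4-benzyloxyphenyl)-4,7-dimethoxy-3-methyl-1-benzofuran-2-yl]ethanol
Conditions: TBAF (1.2 equiv), THF, 0 °C to rt
Reagents that add atoms: none
Why: Fluoride-mediated desilylation driven by the strong Si–F bond; the benzyl ether, the aryl methyl ethers and the benzofuran are inert to TBAF.

Step 9
Reactants: 17 2-[6-(4-benzyloxyphenyl)-4,7-dimethoxy-3-methyl-1-benzofuran-2-yl]ethanol
Product: 19 [6-(4-benzyloxyphenyl)-4,7-dimethoxy-3-methyl-1-benzofuran-2-yl]acetic acid, via arylacetaldehyde 18 (not isolated)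
Conditions: TEMPO (cat.), NaClO2 (2 equiv), NaOCl (cat.), MeCN/phosphate buffer (pH 6.7), 35 °C
Reagents that add atoms: sodium chlorite, [Na+].[O-]Cl=O
Why: Nitroxyl-catalysed oxidation of the primary alcohol to aldehyde 18 coupled to in-flask chlorite oxidation to the acid (Zhao variant of the Anelli and Pinnick oxidations), a protocol established for electron-rich 2-arylethanols because hypochlorite stays catalytic and the enolisable aldehyde never accumulates.

Step 10
Reactants: 19 [6-(4-benzyloxyphenyl)-4,7-dimethoxy-3-methyl-1-benzofuran-2-yl]acetic acid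
Product: 20 methyl [6-(4-benzyloxyphenyl)-4,7-dimethoxy-3-methyl-1-benzofuran-2-yl]acetate
Conditions: TMSCHN2, PhMe/MeOH (4:1), 0 °C to rt
Reagents that add atoms: (trimethylsilyl)diazomethane, C[Si](C)(C)C=[N+]=[N-]
Why: Methyl esterification with (trimethylsilyl)diazomethane: the acid protonates the diazoalkane, methanol removes the silyl group and the carboxylate is O-methylated, under neutral conditions that cannot C-alkylate the acidic CH2.

Step 11
Reactants: 20 methyl [6-(4-benzyloxyphenyl)-4,7-dimethoxy-3-methyl-1-benzofuran-2-yl]acetate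
Product: 21 phenylcandilide B, methyl [6-(4-hydroxyphenyl)-4,7-dimethoxy-3-methyl-1-benzofuran-2-yl]acetate
Conditions: H2 (1 atm), 10% Pd/C, EtOAc/MeOH, rt
Reagents that add atoms: none
Why: Catalytic hydrogenolysis of the benzyl ether on palladium; the tetrasubstituted furan C2=C3 bond, the ester and the aryl methyl ethers should not be reduced at ambient pressure and temperature.

Compound list
1 | 2-hydroxy-5-methoxybenzaldehyde | COc1ccc(O)c(C=O)c1 | starting material
2 | 3-bromo-2-hydroxy-5-methoxybenzaldehyde | COc1cc(Br)c(O)c(C=O)c1 | intermediate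
3 | 3-bromo-2,5-dimethoxybenzaldehyde | COc1cc(Br)c(OC)c(C=O)c1 | intermediate
4 | 3-bromo-2,5-dimethoxyphenyl formate | COc1cc(Br)c(OC)c(OC=O)c1 | intermediate
5 | 3-bromo-2,5-dimethoxyphenol | COc1cc(Br)c(OC)c(O)c1 | intermediate
6 | 3-bromo-2,5-dimethoxyphenyl acetate | COc1cc(Br)c(OC)c(OC(C)=O)c1 | intermediate
7 | difluoroboron chelate of 1-(4-bromo-2-hydroxy-3,6-dimethoxyphenyl)ethanone (six-membered O–B–O ring through the phenol and carbonyl oxygens) | CC1=[O+][B-](F)(F)Oc2c(OC)c(Br)cc(OC)c12 | intermediate
8 | 1-(4-bromo-2-hydroxy-3,6-dimethoxyphenyl)ethanone | CC(=O)c1c(O)c(OC)c(Br)cc1OC | intermediate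
9 | 4-(benzyloxy)phenylboronic acid | OB(O)c1ccc(OCc2ccccc2)cc1 | starting material
10 | 1-[4-(4-benzyloxyphenyl)-2-hydroxy-3,6-dimethoxyphenyl]ethanone | CC(=O)c1c(O)c(OC)c(-c2ccc(OCc3ccccc3)cc2)cc1OC | intermediate
11 | 4-methylbenzenesulfonohydrazide | Cc1ccc(S(=O)(=O)NN)cc1 | starting material
12 | N'-{(E)-1-[4-(4-benzyloxyphenyl)-2-hydroxy-3,6-dimethoxyphenyl]ethylidene}-4-methylbenzenesulfonohydrazide | C/C(=N\NS(=O)(=O)c1ccc(C)cc1)c1c(O)c(OC)c(-c2ccc(OCc3ccccc3)cc2)cc1OC | intermediate
13 | tert-butyldimethyl(prop-2-yn-1-yloxy)silane | C#CCO[Si](C)(C)C(C)(C)C | starting material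
14 | 3-(4-benzyloxyphenyl)-6-(1-diazoethyl)-2,5-dimethoxyphenol | CC(=[N+]=[N-])c1c(O)c(OC)c(-c2ccc(OCc3ccccc3)cc2)cc1OC | intermediate
15 | 3-(4-benzyloxyphenyl)-6-[5-(tert-butyldimethylsilyloxy)penta-2,3-dien-2-yl]-2,5-dimethoxyphenol (racemic allene) | CC(=C=CCO[Si](C)(C)C(C)(C)C)c1c(O)c(OC)c(-c2ccc(OCc3ccccc3)cc2)cc1OC | intermediate
16 | tert-butyl{2-[6-(4-benzyloxyphenyl)-4,7-dimethoxy-3-methyl-1-benzofuran-2-yl]ethoxy}dimethylsilane | Cc1c(CCO[Si](C)(C)C(C)(C)C)oc2c(OC)c(-c3ccc(OCc4ccccc4)cc3)cc(OC)c12 | intermediate
17 | 2-[6-(4-benzyloxyphenyl)-4,7-dimethoxy-3-methyl-1-benzofuran-2-yl]ethanol | Cc1c(CCO)oc2c(OC)c(-c3ccc(OCc4ccccc4)cc3)cc(OC)c12 | intermediate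
18 | [6-(4-benzyloxyphenyl)-4,7-dimethoxy-3-methyl-1-benzofuran-2-yl]acetaldehyde | Cc1c(CC=O)oc2c(OC)c(-c3ccc(OCc4ccccc4)cc3)cc(OC)c12 | intermediate
19 | [6-(4-benzyloxyphenyl)-4,7-dimethoxy-3-methyl-1-benzofuran-2-yl]acetic acid | Cc1c(CC(=O)O)oc2c(OC)c(-c3ccc(OCc4ccccc4)cc3)cc(OC)c12 | intermediate
20 | methyl [6-(4-benzyloxyphenyl)-4,7-dimethoxy-3-methyl-1-benzofuran-2-yl]acetate | COC(=O)Cc1oc2c(OC)c(-c3ccc(OCc4ccccc4)cc3)cc(OC)c2c1C | intermediate
21 | phenylcandilide B, methyl [6-(4-hydroxyphenyl)-4,7-dimethoxy-3-methyl-1-benzofuran-2-yl]acetate | COC(=O)Cc1oc2c(OC)c(-c3ccc(O)cc3)cc(OC)c2c1C | target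

Total step count: 11
Longest linear sequence: 11 steps (1 to 21); compounds 9, 11 and 13 are purchased.

Steps most likely to fail

Step 7. The copper carbene may be diverted into 1,2-hydride shift or azine formation, coupling at the doubly ortho-substituted carbene carbon may be slow, or the propargyl-to-allene isomerisation and ring closure may stall. The fallback sets out from ketone 10 and comes back to the route at acid 19, bypassing steps 6 to 9. Ketone 10 would be heated with chloroacetone and K2CO3 in DMF (Rap–Stoermer-type annulation). O-alkylation should give 1-[2-acetyl-5-(4-benzyloxyphenyl)-3,6-dimethoxyphenoxy]propan-2-one F1, and intramolecular aldol condensation should then give 1-[6-(4-benzyloxyphenyl)-4,7-dimethoxy-3-methyl-1-benzofuran-2-yl]ethanone F2. A Willgerodt–Kindler reaction (S8, morpholine, 130 °C) should move the oxidised carbon to the chain end and give 2-[6-(4-benzyloxyphenyl)-4,7-dimethoxy-3-methyl-1-benzofuran-2-yl]-1-(morpholin-4-yl)ethanethione F3. Hydrolysis with KOH in aqueous EtOH at reflux and acidification should give acid 19.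

Step 4. The acyl group may migrate to the para carbon, the rearrangement may stop at the acetate, or a methyl ether may be lost under the hot Lewis acid. The fallback sets out from phenol 5 and comes back at ketone 8, replacing the rearrangement by a chelation-controlled ortho C–C bond formation. Magnesium-phenoxide-directed formylation (MgCl2, Et3N, paraformaldehyde, MeCN, reflux) can only reach the free ortho carbon and should give 4-bromo-2-hydroxy-3,6-dimethoxybenzaldehyde F4. Addition of MeMgBr (2.5 equiv, THF, 0 °C) should give racemic 1-(4-bromo-2-hydroxy-3,6-dimethoxyphenyl)ethanol F5, and oxidation of the benzylic alcohol with MnO2 in CH2Cl2 should give 8.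

Step 9. Ring chlorination by hypochlorite or oxidative degradation at the enolisable aldehyde stage may erode the material. The fallback sets out from alcohol 17 and comes back at acid 19, separating the two oxidation levels and using no hypochlorite and no nitroxyl cycle. Dess–Martin periodinane (NaHCO3, CH2Cl2, 0 °C) should give aldehyde 18, which would be isolated quickly and oxidised with NaClO2, NaH2PO4 and excess 2-methyl-2-butene as chlorine scavenger in t-BuOH/H2O to give 19.

Further compounds
F1 | step 7 | 1-[2-acetyl-5-(4-benzyloxyphenyl)-3,6-dimethoxyphenoxy]propan-2-one | CC(=O)COc1c(C(C)=O)c(OC)cc(-c2ccc(OCc3ccccc3)cc2)c1OC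
F2 | step 7 | 1-[6-(4-benzyloxyphenyl)-4,7-dimethoxy-3-methyl-1-benzofuran-2-yl]ethanone | CC(=O)c1oc2c(OC)c(-c3ccc(OCc4ccccc4)cc3)cc(OC)c2c1C
F3 | step 7 | 2-[6-(4-benzyloxyphenyl)-4,7-dimethoxy-3-methyl-1-benzofuran-2-yl]-1-(morpholin-4-yl)ethanethione | S=C(Cc1oc2c(OC)c(-c3ccc(OCc4ccccc4)cc3)cc(OC)c2c1C)N1CCOCC1
F4 | step 4 | 4-bromo-2-hydroxy-3,6-dimethoxybenzaldehyde | O=Cc1c(O)c(OC)c(Br)cc1OC
F5 | step 4 | 1-(4-bromo-2-hydroxy-3,6-dimethoxyphenyl)ethanol (racemic) | CC(O)c1c(O)c(OC)c(Br)cc1OC
F0 | step 9 | none | none
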